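The disconnection on which everything rests is the C3–C4 bond of the succinic anhydride ring. Ring C3 is a methine that bears the C4H2–C5(=O) arm and sits between the side-chain carbinol carbon and carbonyl C2, which is the imprint of an acetate enolate delivered to an alkene terminus. An Ireland–Claisen rearrangement of a D-mannitol-derived (S)-configured E-allylic acetate, whose far alkene carbon carries an (S)-dioxolane, forges that bond, relays the carbinol chirality to ring C3 and leaves an E-alkene as the masked C2 carboxyl, all in one operation. Lactone chemistry, a cuprate allylation and a late enal cross-metathesis then complete the molecule.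

Key step: step 6

Remark: the target is read as (3S) at ring C3 and (R) at the carbinol carbon with an E-enal, and its hydroxy anhydride is assumed isolable, since acyl transfer to the hydroxyl would pass through a strained dioxabicyclo[2.2.1]heptane intermediate; 1, 21 and 22 are bought.

Step 1
Reactants: 1 1,2:5,6-di-O-isopropylidene-D-mannitol
Product: 2 1,2:5,6-di-O-isopropylidene-3,4-O-thiocarbonyl-D-mannitol (trans-4,5-disubstituted 1,3-dioxolane-2-thione)
Conditions: 1,1'-thiocarbonyldiimidazole, toluene, 110 °C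
Reagents that add atoms: 1,1'-thiocarbonyldiimidazole, S=C(n1ccnc1)n1ccnc1
Why: Thiocarbonyl transfer from the bis-imidazolide to the free 3,4-diol closes the cyclic thionocarbonate (first half of a Corey–Winter olefination) and leaves both acetonides untouched.

Step 2
Reactants: 2 1,2:5,6-di-O-isopropylidene-3,4-O-thiocarbonyl-D-mannitol
Product: 3 (E)-1,2-bis[(4S)-2,2-dimethyl-1,3-dioxolan-4-yl]ethene
Conditions: P(OMe)3 (neat), 110 °C
Reagents that add atoms: none
Why: Thiophilic attack of the phosphite and stereospecific syn cycloreversion (Corey–Winter olefination) should turn the threo-derived trans thionocarbonate into the E-alkene; the dioxolane centres are untouched and change from R to S only because their neighbour becomes olefinic.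

Step 3
Reactants: 3 (E)-1,2-bis[(4S)-2,2-dimethyl-1,3-dioxolan-4-yl]ethene
Product: 4 (2S,3E)-4-[(4S)-2,2-dimethyl-1,3-dioxolan-4-yl]but-3-ene-1,2-diol
Conditions: AcOH/H2O (7:3), rt, stopped near half conversion; recovered 3 recycled
Reagents that add atoms: none
Why: Acid-catalysed acetal hydrolysis frees one of two homotopic diols, so no regiochemical question arises, and unreacted 3 and re-acetalised tetraol can be returned to the step.

Step 4
Reactants: 4 (2S,3E)-4-[(4S)-2,2-dimethyl-1,3-dioxolan-4-yl]but-3-ene-1,2-diol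
Product: 5 (2S,3E)-1-(tert-butyldiphenylsilyloxy)-4-[(4S)-2,2-dimethyl-1,3-dioxolan-4-yl]but-3-en-2-ol
Conditions: TBDPSCl, imidazole, CH2Cl2, 0 °C
Reagents that add atoms: tert-butyl(chloro)diphenylsilane, CC(C)(C)[Si](Cl)(c1ccccc1)c1ccccc1
Why: Silylation with the bulky chlorosilane is selective for the primary hydroxyl of the 1,2-diol, and this silyl ether later survives the aqueous acid of step 7.

Step 5
Reactants: 5 (2S,3E)-1-(tert-butyldiphenylsilyloxy)-4-[(4S)-2,2-dimethyl-1,3-dioxolan-4-yl]but-3-en-2-ol
Product: 6 (2S,3E)-1-(tert-butyldiphenylsilyloxy)-4-[(4S)-2,2-dimethyl-1,3-dioxolan-4-yl]but-3-en-2-yl acetate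
Conditions: Ac2O, pyridine, DMAP (cat.), CH2Cl2, 0 °C to rt
Reagents that add atoms: acetic anhydride, CC(=O)OC(C)=O
Why: DMAP-catalysed O-acylation of the secondary allylic alcohol proceeds with retention at the carbinol carbon and without allylic transposition.

Step 6
Reactants: 6 (2S,3E)-1-(tert-butyldiphenylsilyloxy)-4-[(4S)-2,2-dimethyl-1,3-dioxolan-4-yl]but-3-en-2-yl acetate
Product: 9 (3R,4E)-6-(tert-butyldiphenylsilyloxy)-3-[(4S)-2,2-dimethyl-1,3-dioxolan-4-yl]hex-4-enoic acid, via trimethylsilyl ketene acetal 7 (not isolated), via trimethylsilyl ester 8 (not isolated)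
Conditions: LiN(iPr)2, Me3SiCl/Et3N, THF, −78 °C to rt, then 60 °C; H2O, pH 5 (citric acid)
Reagents that add atoms: none
Why: LiN(iPr)2 deprotonates the acetate at −78 °C in the presence of Me3SiCl, so the enolate is trapped on oxygen as ketene acetal 7, which on warming undergoes a concerted suprafacial [3,3] shift to silyl ester 8, and mild aqueous work-up frees acid 9. The closest known reaction type is the Ireland–Claisen rearrangement of secondary E-allylic acetates with 1,3-chirality transfer. No ring is closed; the step forms only the future ring C3–C4 bond and a new E-alkene. The new stereocentre (future ring C3, R in 9) is controlled by the (S) carbinol: in the chair transition state the CH2OSi group is equatorial, so the C–O bond breaks and the C–C bond forms on the same face of the E-alkene. The step needs one alkene face and the chair over the boat; the E-geometry and the equatorial preference of the silyloxymethyl group secure both, and the weak facial bias of the dioxolane on an E-alkene should not override them. Leakage through the axial chair would give the Z-alkene epimer, which ends as the cis lactone and can be removed after step 7.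

Step 7
Reactants: 9 (3R,4E)-6-(tert-butyldiphenylsilyloxy)-3-[(4S)-2,2-dimethyl-1,3-dioxolan-4-yl]hex-4-enoic acid
Product: 11 (4R,5S)-4-[(1E)-3-(tert-butyldiphenylsilyloxy)prop-1-en-1-yl]-5-(hydroxymethyl)oxolan-2-one, via dihydroxy acid 10 (not isolated)
Conditions: AcOH/H2O (4:1), 45 °C; then toluene azeotrope
Reagents that add atoms: none
Why: Aqueous acetic acid hydrolyses the acetonide without cleaving the silyl ether, and the freed secondary hydroxyl closes the five-membered lactone in preference to the six-membered one through the primary hydroxyl (acid-catalysed lactonisation), with alkenyl and hydroxymethyl trans as fixed by the two existing centres.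

Step 8
Reactants: 11 (4R,5S)-4-[(1E)-3-(tert-butyldiphenylsilyloxy)prop-1-en-1-yl]-5-(hydroxymethyl)oxolan-2-one
Product: 13 (2S,3S)-2-(hydroxymethyl)-5-oxooxolane-3-carboxylic acid, via lactone aldehyde 12 (not isolated)
Conditions: O3, acetone/H2O (9:1), 0 °C; then NaClO2, NaH2PO4, 2-methylbut-2-ene, t-BuOH/H2O, 0 °C to rt
Reagents that add atoms: ozone, [O-][O+]=O; water, O; sodium chlorite, [Na+].[O-]Cl=O
Why: Ozonolysis in wet solvent gives the aldehydes directly and buffered chlorite (Pinnick oxidation) converts them into acids without epimerising the centre next to the new carboxyl or eliminating the β-acyloxy group; the lipophilic silyloxyacetic acid is removed as its ester after step 9.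

Step 9
Reactants: 13 (2S,3S)-2-(hydroxymethyl)-5-oxooxolane-3-carboxylic acid
Product: 14 methyl (2S,3S)-2-(hydroxymethyl)-5-oxooxolane-3-carboxylate
Conditions: Me3SiCHN2, toluene/MeOH (3:1), 0 °C
Reagents that add atoms: trimethylsilyldiazomethane, C[Si](C)(C)C=[N+]=[N-]
Why: Esterification with the diazoalkane is neutral, so neither the lactone nor the free primary alcohol reacts and no translactonisation can set in.

Step 10
Reactants: 14 methyl (2S,3S)-2-(hydroxymethyl)-5-oxooxolane-3-carboxylate
Product: 15 methyl (2S,3S)-5-oxo-2-{[(trifluoromethanesulfonyl)oxy]methyl}oxolane-3-carboxylate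
Conditions: Tf2O, 2,6-lutidine, CH2Cl2, −78 to −30 °C; used at once
Reagents that add atoms: trifluoromethanesulfonic anhydride, O=S(=O)(OS(=O)(=O)C(F)(F)F)C(F)(F)F
Why: O-Sulfonylation of the primary alcohol with a hindered pyridine base gives the triflate, which the trans-disposed ester carbonyl cannot capture intramolecularly.

Step 11
Reactants: 15 methyl (2S,3S)-5-oxo-2-{[(trifluoromethanesulfonyl)oxy]methyl}oxolane-3-carboxylate
Product: 16 methyl (2R,3S)-5-oxo-2-(prop-2-en-1-yl)oxolane-3-carboxylate
Conditions: (CH2=CH)2CuMgBr (from 2 CH2=CHMgBr and CuI), THF, −78 to −40 °C; aq. NH4Cl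
Reagents that add atoms: vinylmagnesium bromide, C=C[Mg]Br
Why: SN2 displacement of the primary triflate by a vinyl group of the magnesium cuprate (cuprate–triflate coupling) is faster at low temperature than addition to the ester or lactone carbonyl and touches neither stereocentre, the change of descriptor at C2 being a priority effect only.

Step 12
Reactants: 16 methyl (2R,3S)-5-oxo-2-(prop-2-en-1-yl)oxolane-3-carboxylate
Product: 17 dilithium (2S)-2-[(1R)-1-hydroxybut-3-en-1-yl]butanedioate
Conditions: LiOH (2.1 equiv), THF/H2O (3:1), 0 °C to rt; evaporated to dryness, salt used crude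
Reagents that add atoms: lithium hydroxide, [Li+].[OH-]
Why: Saponification opens the lactone and cleaves the methyl ester at the acyl carbons, so both centres are retained, and keeping the product as its dicarboxylate salt prevents relactonisation and enolisation.

Step 13
Reactants: 17 dilithium (2S)-2-[(1R)-1-hydroxybut-3-en-1-yl]butanedioate
Product: 19 (2S)-2-[(1R)-1-(triethylsilyloxy)but-3-en-1-yl]butanedioic acid, via tris(triethylsilyl) derivative 18 (not isolated)
Conditions: Et3SiCl, imidazole, DMF, 0 °C to rt; then H2O/THF, 0 °C; pH 4–5 (NaH2PO4), extraction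
Reagents that add atoms: chlorotriethylsilane, CC[Si](Cl)(CC)CC
Why: Exhaustive silylation converts the carboxylates into labile silyl esters and the secondary hydroxyl into its silyl ether, and mild aqueous hydrolysis then cleaves only the silyl esters, leaving a hydroxyl-protected diacid that cannot lactonise.

Step 14
Reactants: 19 (2S)-2-[(1R)-1-(triethylsilyloxy)but-3-en-1-yl]butanedioic acid
Product: 20 (3S)-3-[(1R)-1-(triethylsilyloxy)but-3-en-1-yl]oxolane-2,5-dione
Conditions: DCC, CH2Cl2, 0 °C to rt; filtration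
Reagents that add atoms: none
Why: Carbodiimide-mediated cyclodehydration of a succinic acid closes the five-membered anhydride under neutral conditions that spare the silyl ether and the centre at ring C3.

Step 15
Reactants: 21 2-methylprop-2-en-1-ol; 22 (2E,6E)-farnesyl bromide
Product: 24 (5E,9E)-6,10,14-trimethyl-2-methylidenepentadeca-5,9,13-trien-1-ol, via dilithio dianion 23 (not isolated)
Conditions: n-BuLi (2.1 equiv), TMEDA, Et2O, 0 °C to rt; then 22, THF, −78 to 0 °C
Reagents that add atoms: none
Why: Alkoxide-directed allylic lithiation gives a symmetrical 2-substituted allyl anion whose C-alkylation by the primary allylic bromide at its α-carbon (SN2) should give the homologated 2-methylene alcohol with the E,E-geometry of the farnesyl unit intact.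

Step 16
Reactants: 24 (5E,9E)-6,10,14-trimethyl-2-methylidenepentadeca-5,9,13-trien-1-ol
Product: 25 (5E,9E)-6,10,14-trimethyl-2-methylidenepentadeca-5,9,13-trienal
Conditions: MnO2 (activated, excess), CH2Cl2, rt; used fresh
Reagents that add atoms: none
Why: Activated MnO2 oxidises the allylic primary alcohol to the 2-alkylacrolein (allylic oxidation) without touching the trisubstituted alkenes.

Step 17
Reactants: 20 (3S)-3-[(1R)-1-(triethylsilyloxy)but-3-en-1-yl]oxolane-2,5-dione; 25 (5E,9E)-6,10,14-trimethyl-2-methylidenepentadeca-5,9,13-trienal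
Product: 26 (2E,5E,9E)-2-{(3R)-3-[(3S)-2,5-dioxooxolan-3-yl]-3-(triethylsilyloxy)propylidene}-6,10,14-trimethylpentadeca-5,9,13-trienal
Conditions: second-generation Hoveyda–Grubbs catalyst RuCl2(H2IMes)(=CH-C6H4-2-OiPr) (5–10 mol %), 25 (3 equiv), CH2Cl2, 40 °C
Reagents that add atoms: none
Why: Olefin cross-metathesis of a terminal alkene with a 2-alkylacrolein is known to give the trisubstituted enal with the formyl group trans to the new substituent (E), driven by loss of ethene; the anhydride and silyl ether are inert and the trisubstituted chain alkenes should react more slowly than the two methylene termini.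

Step 18
Reactants: 26 (2E,5E,9E)-2-{(3R)-3-[(3S)-2,5-dioxooxolan-3-yl]-3-(triethylsilyloxy)propylidene}-6,10,14-trimethylpentadeca-5,9,13-trienal
Product: 27 (2E,5E,9E)-2-{(3R)-3-[(3S)-2,5-dioxooxolan-3-yl]-3-hydroxypropylidene}-6,10,14-trimethylpentadeca-5,9,13-trienal
Conditions: HF·pyridine, dry THF, 0 °C; dilution with EtOAc, brief wash with cold pH 7 buffer
Reagents that add atoms: none
Why: Fluoride-assisted Si–O cleavage removes the triethylsilyl ether quickly under acidic, non-nucleophilic, anhydrous conditions (desilylation), and the freed hydroxyl should not attack the anhydride because that acyl transfer would pass through a strained bicyclic intermediate.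

Compound list
1 | 1,2:5,6-di-O-isopropylidene-D-mannitol | C1[C@H]([C@H]([C@@H]([C@H]2COC(C)(C)O2)O)O)OC(C)(C)O1 | starting material
2 | 1,2:5,6-di-O-isopropylidene-3,4-O-thiocarbonyl-D-mannitol | C1[C@H]([C@@H]3[C@@H]([C@H]2COC(C)(C)O2)OC(=S)O3)OC(C)(C)O1 | intermediate
3 | (E)-1,2-bis[(4S)-2,2-dimethyl-1,3-dioxolan-4-yl]ethene | CC1(C)OC[C@@H](O1)/C=C/[C@H]1COC(C)(C)O1 | intermediate
4 | (2S,3E)-4-[(4S)-2,2-dimethyl-1,3-dioxolan-4-yl]but-3-ene-1,2-diol | OC[C@@H](O)/C=C/[C@H]1COC(C)(C)O1 | intermediate
5 | (2S,3E)-1-(tert-butyldiphenylsilyloxy)-4-[(4S)-2,2-dimethyl-1,3-dioxolan-4-yl]but-3-en-2-ol | CC(C)(C)[Si](c1ccccc1)(c1ccccc1)OC[C@@H](O)/C=C/[C@H]1COC(C)(C)O1 | intermediate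
6 | (2S,3E)-1-(tert-butyldiphenylsilyloxy)-4-[(4S)-2,2-dimethyl-1,3-dioxolan-4-yl]but-3-en-2-yl acetate | CC(=O)O[C@H](CO[Si](c1ccccc1)(c1ccccc1)C(C)(C)C)/C=C/[C@H]1COC(C)(C)O1 | intermediate
7 | trimethylsilyl ketene acetal of 6 | C=C(O[Si](C)(C)C)O[C@H](CO[Si](c1ccccc1)(c1ccccc1)C(C)(C)C)/C=C/[C@H]1COC(C)(C)O1 | intermediate
8 | trimethylsilyl (3R,4E)-6-(tert-butyldiphenylsilyloxy)-3-[(4S)-2,2-dimethyl-1,3-dioxolan-4-yl]hex-4-enoate | C[Si](C)(C)OC(=O)C[C@H](/C=C/CO[Si](c1ccccc1)(c1ccccc1)C(C)(C)C)[C@H]1COC(C)(C)O1 | intermediate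
9 | (3R,4E)-6-(tert-butyldiphenylsilyloxy)-3-[(4S)-2,2-dimethyl-1,3-dioxolan-4-yl]hex-4-enoic acid | OC(=O)C[C@H](/C=C/CO[Si](c1ccccc1)(c1ccccc1)C(C)(C)C)[C@H]1COC(C)(C)O1 | intermediate
10 | (3R,4E)-6-(tert-butyldiphenylsilyloxy)-3-[(1S)-1,2-dihydroxyethyl]hex-4-enoic acid | OC(=O)C[C@H](/C=C/CO[Si](c1ccccc1)(c1ccccc1)C(C)(C)C)[C@H](O)CO | intermediate
11 | (4R,5S)-4-[(1E)-3-(tert-butyldiphenylsilyloxy)prop-1-en-1-yl]-5-(hydroxymethyl)oxolan-2-one | O=C1C[C@H](/C=C/CO[Si](c2ccccc2)(c2ccccc2)C(C)(C)C)[C@@H](CO)O1 | intermediate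
12 | (2S,3S)-2-(hydroxymethyl)-5-oxooxolane-3-carbaldehyde | O=C1C[C@H](C=O)[C@@H](CO)O1 | intermediate
13 | (2S,3S)-2-(hydroxymethyl)-5-oxooxolane-3-carboxylic acid | O=C1C[C@H](C(=O)O)[C@@H](CO)O1 | intermediate
14 | methyl (2S,3S)-2-(hydroxymethyl)-5-oxooxolane-3-carboxylate | O=C1C[C@H](C(=O)OC)[C@@H](CO)O1 | intermediate
15 | methyl (2S,3S)-5-oxo-2-{[(trifluoromethanesulfonyl)oxy]methyl}oxolane-3-carboxylate | O=C1C[C@H](C(=O)OC)[C@@H](COS(=O)(=O)C(F)(F)F)O1 | intermediate
16 | methyl (2R,3S)-5-oxo-2-(prop-2-en-1-yl)oxolane-3-carboxylate | O=C1C[C@H](C(=O)OC)[C@@H](CC=C)O1 | intermediate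
17 | dilithium (2S)-2-[(1R)-1-hydroxybut-3-en-1-yl]butanedioate | [Li+].[Li+].[O-]C(=O)C[C@H](C(=O)[O-])[C@@H](CC=C)O | intermediate
18 | bis(triethylsilyl) (2S)-2-[(1R)-1-(triethylsilyloxy)but-3-en-1-yl]butanedioate | CC[Si](CC)(CC)OC(=O)C[C@H](C(=O)O[Si](CC)(CC)CC)[C@@H](CC=C)O[Si](CC)(CC)CC | intermediate
19 | (2S)-2-[(1R)-1-(triethylsilyloxy)but-3-en-1-yl]butanedioic acid | OC(=O)C[C@H](C(=O)O)[C@@H](CC=C)O[Si](CC)(CC)CC | intermediate
20 | (3S)-3-[(1R)-1-(triethylsilyloxy)but-3-en-1-yl]oxolane-2,5-dione | C=CC[C@@H](O[Si](CC)(CC)CC)[C@@H]1CC(=O)OC1=O | intermediate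
21 | 2-methylprop-2-en-1-ol (methallyl alcohol) | CC(=C)CO | starting material
22 | (2E,6E)-farnesyl bromide | CC(C)=CCC/C(C)=C/CC/C(C)=C/CBr | starting material
23 | lithium 2-(lithiomethyl)prop-2-en-1-olate | [Li]CC(=C)CO[Li] | intermediate
24 | (5E,9E)-6,10,14-trimethyl-2-methylidenepentadeca-5,9,13-trien-1-ol | CC(C)=CCC/C(C)=C/CC/C(C)=C/CCC(=C)CO | intermediate
25 | (5E,9E)-6,10,14-trimethyl-2-methylidenepentadeca-5,9,13-trienal | CC(C)=CCC/C(C)=C/CC/C(C)=C/CCC(=C)C=O | intermediate
26 | (2E,5E,9E)-2-{(3R)-3-[(3S)-2,5-dioxooxolan-3-yl]-3-(triethylsilyloxy)propylidene}-6,10,14-trimethylpentadeca-5,9,13-trienal | CC(C)=CCC/C(C)=C/CC/C(C)=C/CC/C(C=O)=C\C[C@@H](O[Si](CC)(CC)CC)[C@@H]1CC(=O)OC1=O | intermediate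
27 | (2E,5E,9E)-2-{(3R)-3-[(3S)-2,5-dioxooxolan-3-yl]-3-hydroxypropylidene}-6,10,14-trimethylpentadeca-5,9,13-trienal | CC(C)=CCC/C(C)=C/CC/C(C)=C/CC/C(C=O)=C\C[C@@H](O)[C@@H]1CC(=O)OC1=O | target

Total step count: 18 (16 in the main line, 2 for enal 25).
Longest linear sequence: 16 steps (steps 1–14, 17 and 18, from 1).

Steps most likely to fail

Step 17. The ruthenium carbene may also engage the trisubstituted alkenes of the farnesyl chain (chain scission, secondary metathesis of 26), and the hindered, electron-poor methylene of 25 may react so slowly that 20 only dimerises. The fallback replaces metathesis by a Wittig olefination; it sets out from 20 and 22 and comes back at 26. Ozonolysis of 20 (O3, CH2Cl2, −78 °C; PPh3) gives (3R)-3-[(3S)-2,5-dioxooxolan-3-yl]-3-(triethylsilyloxy)propanal F1. In parallel, the lithium enolate of tert-butyl acetate is alkylated with 22 to tert-butyl (4E,8E)-5,9,13-trimethyltetradeca-4,8,12-trienoate F2, and LiAlH4 reduces this to (4E,8E)-5,9,13-trimethyltetradeca-4,8,12-trien-1-ol F3. CBr4/PPh3 gives (6E,10E)-14-bromo-2,6,10-trimethyltetradeca-2,6,10-triene F4, and PPh3 in hot MeCN gives [(4E,8E)-5,9,13-trimethyltetradeca-4,8,12-trien-1-yl]triphenylphosphonium bromide F5. C-Formylation of its ylide (n-BuLi, then ethyl formate, two ylide equivalents per formate) gives the stabilised ylide (5E,9E)-6,10,14-trimethyl-2-(triphenyl-λ5-phosphanylidene)pentadeca-5,9,13-trienal F6. Heating F1 with F6 in toluene at 80 °C should give 26 with the E-geometry typical of α-formyl ylides; the neutral ylide is compatible with the anhydride.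

Step 18. Once the hydroxyl is free, hydrolysis of the anhydride by adventitious water or acyl transfer to the hydroxyl (isomerisation to the lactone acid) may compete during deprotection or work-up. The fallback removes the silyl group before the ring is closed; it sets out from 26 and comes back at 27. The anhydride of 26 is opened with aqueous NaHCO3 in THF to disodium (2S)-2-[(1R,3E,7E,11E)-4-formyl-8,12,16-trimethyl-1-(triethylsilyloxy)heptadeca-3,7,11,15-tetraen-1-yl]butanedioate F7, which carries no acylating group and is desilylated with Bu4NF in THF at 0 °C. Acidification to pH 4–5 at 0 °C and immediate extraction give (2S)-2-[(1R,3E,7E,11E)-4-formyl-1-hydroxy-8,12,16-trimethylheptadeca-3,7,11,15-tetraen-1-yl]butanedioic acid F8. This is closed at once with DCC in CH2Cl2 at −20 °C; without an acyl-transfer catalyst the activated carboxyl should be captured by the neighbouring carboxyl faster than by the secondary hydroxyl.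

Step 3. The two acetonides of 3 hydrolyse at the same rate, so the reaction may run on to the tetraol or stall, and the mono-diol forms only in a statistical amount. The fallback replaces desymmetrisation by olefination and reagent-controlled reduction; it sets out from 1 and comes back at 5. NaIO4 cleavage of 1 (CH2Cl2, aq. NaHCO3) gives (R)-2,2-dimethyl-1,3-dioxolane-4-carbaldehyde F9. Horner–Wadsworth–Emmons reaction with the known dimethyl [3-(tert-butyldiphenylsilyloxy)-2-oxopropyl]phosphonate F10 (LiCl, iPr2NEt, MeCN) gives (3E)-1-(tert-butyldiphenylsilyloxy)-4-[(4S)-2,2-dimethyl-1,3-dioxolan-4-yl]but-3-en-2-one F11. Corey–Bakshi–Shibata reduction with the (S)-methyl oxazaborolidine and BH3·SMe2, the alkenyl group acting as the large substituent, should give the (S)-alcohol 5. The carbinol configuration then rests on reagent control and would be checked (Mosher ester) before step 5.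

Further compounds
F1 | step 17 | (3R)-3-[(3S)-2,5-dioxooxolan-3-yl]-3-(triethylsilyloxy)propanal | O=CC[C@@H](O[Si](CC)(CC)CC)[C@@H]1CC(=O)OC1=O
F2 | step 17 | tert-butyl (4E,8E)-5,9,13-trimethyltetradeca-4,8,12-trienoate | CC(C)=CCC/C(C)=C/CC/C(C)=C/CCC(=O)OC(C)(C)C
F3 | step 17 | (4E,8E)-5,9,13-trimethyltetradeca-4,8,12-trien-1-ol | CC(C)=CCC/C(C)=C/CC/C(C)=C/CCCO
F4 | step 17 | (6E,10E)-14-bromo-2,6,10-trimethyltetradeca-2,6,10-triene | CC(C)=CCC/C(C)=C/CC/C(C)=C/CCCBr
F5 | step 17 | [(4E,8E)-5,9,13-trimethyltetradeca-4,8,12-trien-1-yl]triphenylphosphonium bromide | CC(C)=CCC/C(C)=C/CC/C(C)=C/CCC[P+](c1ccccc1)(c1ccccc1)c1ccccc1.[Br-]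
F6 | step 17 | (5E,9E)-6,10,14-trimethyl-2-(triphenyl-λ5-phosphanylidene)pentadeca-5,9,13-trienal | CC(C)=CCC/C(C)=C/CC/C(C)=C/CCC(C=O)=P(c1ccccc1)(c1ccccc1)c1ccccc1
F7 | step 18 | disodium (2S)-2-[(1R,3E,7E,11E)-4-formyl-8,12,16-trimethyl-1-(triethylsilyloxy)heptadeca-3,7,11,15-tetraen-1-yl]butanedioate | [Na+].[Na+].CC(C)=CCC/C(C)=C/CC/C(C)=C/CC/C(C=O)=C\C[C@@H](O[Si](CC)(CC)CC)[C@H](CC(=O)[O-])C(=O)[O-]
F8 | step 18 | (2S)-2-[(1R,3E,7E,11E)-4-formyl-1-hydroxy-8,12,16-trimethylheptadeca-3,7,11,15-tetraen-1-yl]butanedioic acid | CC(C)=CCC/C(C)=C/CC/C(C)=C/CC/C(C=O)=C\C[C@@H](O)[C@H](CC(=O)O)C(=O)O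
F9 | step 3 | (R)-2,2-dimethyl-1,3-dioxolane-4-carbaldehyde | O=C[C@H]1COC(C)(C)O1
F10 | step 3 | dimethyl [3-(tert-butyldiphenylsilyloxy)-2-oxopropyl]phosphonate | COP(=O)(CC(=O)CO[Si](c1ccccc1)(c1ccccc1)C(C)(C)C)OC
F11 | step 3 | (3E)-1-(tert-butyldiphenylsilyloxy)-4-[(4S)-2,2-dimethyl-1,3-dioxolan-4-yl]but-3-en-2-one | CC(C)(C)[Si](OCC(=O)/C=C/[C@H]1COC(C)(C)O1)(c1ccccc1)c1ccccc1
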